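The route rests on a retro-[4+2] cut of the methylcyclohexene ring A: its two bonds to ring B, CH2–C(geranyl) and CH–C(OH), are made together, last, by an intramolecular Diels–Alder reaction. The step exploits the ring A unit CH2–CH=C(CH3)–CH sitting on the C(geranyl)–C(OH) edge of enone ring B, with its CH shared by cyclopentane ring C: one operation closes rings A and C and sets three stereocentres. The precursor is a dearomatized 3a-hydroxybenzofuranone (ring B fused to dimethyldihydrofuran ring D) bearing an (E)-3-methylpenta-2,4-dienyl arm and a cyclic carbonate, built from a single organocatalytically set centre.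

Key step: step 11

Remark: geranyl = (2E)-3,7-dimethylocta-2,6-dien-1-yl and prenyl = 3-methylbut-2-en-1-yl; from compound 8 on, positions follow the 2,3-dihydrobenzofuran skeleton (O1, C2, C3, C3a, C4 to C7, C7a); ring A = methylcyclohexene, ring B = six-membered enone ring, ring C = cyclopentane, ring D = 2,2-dimethyltetrahydrofuran; 5-bromoresorcinol is assumed to be allylated between its hydroxyls like other 5-substituted resorcinols.

Step 1
Reactants: 1 5-bromoresorcinol; 2 geraniol
Product: 3 5-bromo-2-geranylbenzene-1,3-diol
Conditions: acidic Al2O3, 1,2-dichloroethane, 80 °C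
Reagents that add atoms: none
Why: Friedel–Crafts allylation on acidic alumina should place the allyl unit at C2, the position ortho to both hydroxyls (the two other activated positions are flanked by bromine), with the (E) alkene retained; the product keeps a mirror plane, so its two free ring positions and its two hydroxyls are still equivalent.

Step 2
Reactants: 3 5-bromo-2-geranylbenzene-1,3-diol; 4 ethyl (E)-4-oxobut-2-enoate
Product: 6 ethyl (4S)-5-bromo-8-geranyl-7-hydroxy-2-methoxychromane-4-carboxylate (both C2 epimers), via lactol 5 (not isolated)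
Conditions: (R)-α,α-diphenylprolinol trimethylsilyl ether (20 mol %), PhCO2H (20 mol %), CH2Cl2, 0 °C; then MeOH, PPTS, rt
Reagents that add atoms: methanol, CO
Why: Iminium-catalysed Friedel–Crafts alkylation/hemiacetalisation of a phenol with an enal: the ring carbon ortho and para to the hydroxyls adds to the β-carbon of the iminium ion (the carbon α to the ester) on the face left open by the diphenyl(silyloxy)methyl group of the (R)-catalyst, which should set the lone stereocentre as (4S), and the neighbouring hydroxyl closes the lactol, trapped as its methyl acetal so that one phenol is masked and the other stays free.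

Step 3
Reactants: 6 ethyl (4S)-5-bromo-8-geranyl-7-hydroxy-2-methoxychromane-4-carboxylate
Product: 7 2-[(4S)-5-bromo-8-geranyl-7-hydroxy-2-methoxychroman-4-yl]propan-2-ol
Conditions: MeMgBr (4 equiv), CeCl3, THF, −78 to 0 °C; aq. NH4Cl
Reagents that add atoms: methylmagnesium bromide, C[Mg]Br
Why: Double Grignard addition to the ester under organocerium conditions (low basicity, so the α-aryl ester is not enolised and C4 is not epimerised) should give the tertiary alcohol, the acetal and the aryl bromide being inert.

Step 4
Reactants: 7 2-[(4S)-5-bromo-8-geranyl-7-hydroxy-2-methoxychroman-4-yl]propan-2-ol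
Product: 8 (3S)-5-geranyl-2,2-dimethyl-2,3-dihydrobenzofuran-6-ol bridged from C3 to the C4 oxygen by CH2–CH(OCH3) (cyclic methyl acetal)
Conditions: Pd(OAc)2 (5 mol %), 2-(di-tert-butylphosphino)-1,1'-binaphthyl (6 mol %), Cs2CO3, toluene, 80 °C
Reagents that add atoms: none
Why: Palladium-catalysed intramolecular C–O coupling (Buchwald–Hartwig etherification) of the tertiary alkoxide, which has no β-hydrogen, with the neighbouring C–Br bond should close ring D under non-ionising conditions, so the benzylic stereocentre is untouched.

Step 5
Reactants: 8 tricyclic phenol; 9 prenyl bromide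
Product: 10 7-prenyl derivative of 8
Conditions: NaH (1.1 equiv), toluene, 0 °C; then 9, 0 °C to rt
Reagents that add atoms: none
Why: C-Alkylation of the sodium phenoxide in toluene, where the tight ion pair favours attack through the ortho carbon over oxygen, should install the prenyl group at C7, the only unsubstituted ring position; the dienone first formed tautomerises back to the phenol.

Step 6
Reactants: 10 7-prenyl tricyclic phenol
Product: 11 quinol acetal (3a-hydroxy-6-oxo form of 10 with C4=C5 and C7=C7a double bonds, 3a-OH cis to H-3, acetal bridge intact)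
Conditions: PhI(OAc)2 (1.05 equiv), MeCN–H2O (4:1), 0 °C
Reagents that add atoms: water, O
Why: Oxidative dearomatisation with the trivalent iodine reagent (para-quinol formation): water should add to the phenoxonium ion at C3a, para to the only free phenol, and because C3 is held in both the five- and the six-membered fused ring the new hydroxyl can only come in cis to H-3, which sets C3a.

Step 7
Reactants: 11 quinol acetal
Product: 12 (3S,3aR)-2-[5-geranyl-3a,4-dihydroxy-2,2-dimethyl-6-oxo-7-prenyl-3,3a-dihydrobenzofuran-3-yl]acetaldehyde (C4 enol)
Conditions: PPTS (cat.), acetone–H2O (9:1), rt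
Reagents that add atoms: water, O
Why: After dearomatisation the acetal oxygen at C4 is a vinylogous carboxylate leaving group, so mild acid-catalysed acetal hydrolysis should release the aldehyde and the C4 enol without ionising the tertiary carbinol.

Step 8
Reactants: 12 hydroxy enol aldehyde
Product: 13 cyclic 3a,4-carbonate of 12
Conditions: 1,1'-carbonyldiimidazole, CH2Cl2, 0 °C to rt
Reagents that add atoms: 1,1'-carbonyldiimidazole, O=C(n1ccnc1)n1ccnc1
Why: Carbonate formation from a cis-1,2-diol equivalent: the C4 enol hydroxyl and the adjacent tertiary C3a hydroxyl should be tied as the five-membered cyclic carbonate (acylation at the C6 oxygen of the other tautomer is reversible and cannot cyclise), which fixes the C6 ketone tautomer, protects the quinol and weakens the donor at C4.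

Step 9
Reactants: 13 carbonate aldehyde
Product: 14 (E)-2-methylbut-2-enal attached through its C4 to C3 of the carbonate-protected bicycle
Conditions: Ph3P=C(CH3)CHO, toluene, 70 °C
Reagents that add atoms: 2-(triphenylphosphoranylidene)propanal, CC(C=O)=P(c1ccccc1)(c1ccccc1)c1ccccc1
Why: Wittig olefination with the stabilised ylide should give the trisubstituted enal with the (E) geometry that stabilised ylides deliver.

Step 10
Reactants: 14 (E)-enal
Product: 15 3-[(2E)-3-methylpenta-2,4-dien-1-yl] triene carbonate
Conditions: Ph3PCH3Br, KN(SiMe3)2, THF, −78 to −20 °C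
Reagents that add atoms: methyltriphenylphosphonium bromide, C[P+](c1ccccc1)(c1ccccc1)c1ccccc1.[Br-]
Why: Wittig methylenation of the enal carbonyl at low temperature, where the cyclic carbonate and the hindered, doubly vinylogous C6 carbonyl are not attacked, should complete the (E)-dienyl arm; the triene is kept cold and used at once.

Step 11
Reactants: 15 triene carbonate
Product: 16 cyclic carbonate of the target (the two tertiary oxygens joined by C=O)
Conditions: toluene (0.01 M), BHT (cat.), 110 °C, sealed tube
Reagents that add atoms: none
Why: Thermal intramolecular Diels–Alder reaction of the (E)-2-methyl-1,3-diene with the tetrasubstituted C4=C5 enone bond of ring B, whose donor oxygen is tamed as an enol carbonate; the closest known reaction type is the type 1 intramolecular Diels–Alder reaction of 1,3,8-nonatrienes with cross-conjugated cyclohexadienones obtained by oxidative dearomatisation. Ring A (six-membered) is closed by the cycloaddition itself and ring C (five-membered) as the tether-enclosed ring of the same event, the CH–C4 bond leading and the CH2–C5 bond that completes ring A lagging in the asynchronous transition state. C4 and C5 are set by suprafacial addition to the face of ring B that carries C3 (the carbonate holds the C3a oxygen on the other face), so both new ring bonds are cis to the tether and geranyl and the C4 oxygen end up cis to the C3a oxygen. The methine carbon of ring A is set by the (E) geometry of the diene together with the endo transition state (diene over ring B, overlap with C6=O), the only one that gives the cis-fused, bowl-shaped A/B/C triad. The step needs site selectivity for C4=C5 over C7=C7a, secured because addition to the latter would build a strained 2-oxabicyclo[2.2.1]heptane, and cis over trans ring fusion, secured by ring D, which pins the tether over the C3a–C4 edge.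

Step 12
Reactants: 16 cyclic carbonate of the target
Product: 17 CNP0323114.1 (target)
Conditions: K2CO3 (0.2 equiv), MeOH, 0 °C
Reagents that add atoms: none
Why: Base-catalysed transesterification with methanol should take off the cyclic carbonate as dimethyl carbonate and free the cis-diol, the low temperature and the catalytic amount of base guarding against retro-aldol opening of the β-hydroxy ketone.

Compound list

1 | 5-bromoresorcinol (5-bromobenzene-1,3-diol) | Oc1cc(Br)cc(O)c1 | starting material
2 | geraniol ((2E)-3,7-dimethylocta-2,6-dien-1-ol) | CC(C)=CCC/C(C)=C/CO | starting material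
3 | 5-bromo-2-geranylbenzene-1,3-diol | CC(C)=CCC/C(C)=C/Cc1c(O)cc(Br)cc1O | intermediate
4 | ethyl (E)-4-oxobut-2-enoate | CCOC(=O)/C=C/C=O | starting material
5 | ethyl (4S)-5-bromo-8-geranyl-2,7-dihydroxychromane-4-carboxylate (lactol, both C2 epimers, not isolated) | CC(C)=CCC/C(C)=C/Cc1c(O)cc(Br)c2c1OC(O)C[C@@H]2C(=O)OCC | intermediate
6 | ethyl (4S)-5-bromo-8-geranyl-7-hydroxy-2-methoxychromane-4-carboxylate (both C2 epimers) | CC(C)=CCC/C(C)=C/Cc1c(O)cc(Br)c2c1OC(OC)C[C@@H]2C(=O)OCC | intermediate
7 | 2-[(4S)-5-bromo-8-geranyl-7-hydroxy-2-methoxychroman-4-yl]propan-2-ol | CC(C)=CCC/C(C)=C/Cc1c(O)cc(Br)c2c1OC(OC)C[C@@H]2C(C)(C)O | intermediate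
8 | (3S)-5-geranyl-2,2-dimethyl-2,3-dihydrobenzofuran-6-ol with a CH2–CH(OCH3) bridge from C3 to the C4 oxygen (peri-fused furochromene, both acetal epimers) | CC(C)=CCC/C(C)=C/Cc1c(O)cc3c2c1OC(OC)C[C@@H]2C(C)(C)O3 | intermediate
9 | prenyl bromide (1-bromo-3-methylbut-2-ene) | CC(C)=CCBr | starting material
10 | 7-prenyl derivative of 8 | CC(C)=CCC/C(C)=C/Cc1c(O)c(CC=C(C)C)c3c2c1OC(OC)C[C@@H]2C(C)(C)O3 | intermediate
11 | quinol acetal: 3a-hydroxy-6-oxo form of 10, C4=C5 and C7=C7a double bonds, 3a-OH cis to H-3, acetal bridge intact | CC(C)=CCC/C(C)=C/CC1=C2OC(OC)C[C@@H]3C(C)(C)OC(=C(CC=C(C)C)C1=O)[C@]23O | intermediate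
12 | (3S,3aR)-2-[5-geranyl-3a,4-dihydroxy-2,2-dimethyl-6-oxo-7-prenyl-3,3a-dihydrobenzofuran-3-yl]acetaldehyde | CC(C)=CCC/C(C)=C/CC1=C(O)[C@]2(O)[C@H](CC=O)C(C)(C)OC2=C(CC=C(C)C)C1=O | intermediate
13 | cyclic 3a,4-carbonate of 12 (configuration unchanged) | CC(C)=CCC/C(C)=C/CC1=C2OC(=O)O[C@]23[C@H](CC=O)C(C)(C)OC3=C(CC=C(C)C)C1=O | intermediate
14 | (E)-2-methylbut-2-enal joined through its C4 to C3 of the carbonate-protected bicycle of 13 | CC(C)=CCC/C(C)=C/CC1=C2OC(=O)O[C@]23[C@H](C/C=C(\C)C=O)C(C)(C)OC3=C(CC=C(C)C)C1=O | intermediate
15 | triene carbonate: 13 with the side chain (2E)-3-methylpenta-2,4-dien-1-yl at C3 | CC(C)=CCC/C(C)=C/CC1=C2OC(=O)O[C@]23[C@H](C/C=C(\C)C=C)C(C)(C)OC3=C(CC=C(C)C)C1=O | intermediate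
16 | cyclic carbonate of the target (carbonate across the two tertiary oxygens, all five stereocentres as in the target) | CC(C)=CCC/C(C)=C/C[C@]12CC=C(C)[C@@H]3C[C@@H]4C(C)(C)OC(=C(CC=C(C)C)C1=O)[C@]4(OC(=O)O5)[C@@]325 | intermediate
17 | CNP0323114.1 | CC(C)=CCC/C(C)=C/C[C@]12CC=C(C)[C@@H]3C[C@@H]4C(C)(C)OC(=C(CC=C(C)C)C1=O)[C@]4(O)[C@@]32O | target

Total step count: 12. Longest linear sequence: 12 steps, from 5-bromoresorcinol 1.

Steps most likely to fail

Step 11. The cycloaddition may stall because the dienophile is tetrasubstituted and still carries an oxygen substituent; thermal breakdown of the quinol carbonate or closure through the trans-fused transition state could then compete. The fallback raises the diene energy instead of forcing the dienophile. It sets out from aldehyde 13. Wittig reaction with 3-(triphenylphosphoranylidene)butan-2-one should give the (E)-enone F1. TBSOTf and Et3N should convert it into the 2-silyloxydiene F2, which should cyclise at lower temperature to the silyl enol ether cycloadduct F3. CsF and PhNTf2 should then give the enol triflate F4 with the double bond fixed in place. Reduction of the triflate with Pd(OAc)2, PPh3, HCO2H and Bu3N comes back to the route at 16.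

Step 2. Carbon–carbon bond formation next to bromine may be slow; reversible oxa-Michael addition, 1,2-addition with chromene formation, or an uncatalysed background reaction could then erode yield and enantioselectivity. The fallback uses chiral Lewis acid catalysis with a two-point-binding acceptor and sets out from 3. Friedel–Crafts alkylation with ethyl (E)-4-(1-methylimidazol-2-yl)-4-oxobut-2-enoate, catalysed by Sc(OTf)3 and the enantiomer of inda-pybox that delivers the (S) centre, should give the acyl imidazole F5. N-Methylation with MeOTf followed by DBU should let the neighbouring phenol displace the imidazolium and form the dihydrocoumarin F6. Reduction with i-Bu2AlH at −78 °C should give lactol 5, and acetalisation as in step 2 comes back to the route at 6.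

Step 6. The iodane may deliver water to an ortho carbon (the geranyl- or prenyl-bearing one) or attack the trisubstituted alkenes of the side chains. The fallback oxygenates the phenolate with singlet oxygen, which adds across the 1,4-positions of the phenol ring and can therefore only functionalise the para carbon. It sets out from 10. Irradiation under O2 with tetraphenylporphyrin and Cs2CO3 in MeOH–CH2Cl2 at −40 °C should give the 3a-hydroperoxide F7, the phenolate being expected to quench singlet oxygen much faster than the alkenes undergo the ene reaction. Reduction with Me2S comes back to the route at 11.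

Further compounds

F1 | step 11 | (E)-3-methylpent-3-en-2-one joined through its C5 to C3 of the carbonate-protected bicycle of 13 | CC(C)=CCC/C(C)=C/CC1=C2OC(=O)O[C@]23[C@H](C/C=C(\C)C(C)=O)C(C)(C)OC3=C(CC=C(C)C)C1=O
F2 | step 11 | 2-(tert-butyldimethylsilyloxy)diene from F1 | CC(C)=CCC/C(C)=C/CC1=C2OC(=O)O[C@]23[C@H](C/C=C(\C)C(=C)O[Si](C)(C)C(C)(C)C)C(C)(C)OC3=C(CC=C(C)C)C1=O
F3 | step 11 | silyl enol ether cycloadduct (16 with OSi(t-Bu)Me2 on the ring A alkene CH carbon) | CC(C)=CCC/C(C)=C/C[C@]12CC(O[Si](C)(C)C(C)(C)C)=C(C)[C@@H]3C[C@@H]4C(C)(C)OC(=C(CC=C(C)C)C1=O)[C@]4(OC(=O)O5)[C@@]325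
F4 | step 11 | enol triflate corresponding to F3 | CC(C)=CCC/C(C)=C/C[C@]12CC(OS(=O)(=O)C(F)(F)F)=C(C)[C@@H]3C[C@@H]4C(C)(C)OC(=C(CC=C(C)C)C1=O)[C@]4(OC(=O)O5)[C@@]325
F5 | step 2 | ethyl (2S)-2-(6-bromo-3-geranyl-2,4-dihydroxyphenyl)-4-(1-methylimidazol-2-yl)-4-oxobutanoate | CC(C)=CCC/C(C)=C/Cc1c(O)cc(Br)c(c1O)[C@H](CC(=O)c1nccn1C)C(=O)OCC
F6 | step 2 | ethyl (4S)-5-bromo-8-geranyl-7-hydroxy-2-oxochromane-4-carboxylate | CC(C)=CCC/C(C)=C/Cc1c(O)cc(Br)c2c1OC(=O)C[C@@H]2C(=O)OCC
F7 | step 6 | 3a-hydroperoxide analogue of 11 | CC(C)=CCC/C(C)=C/CC1=C2OC(OC)C[C@@H]3C(C)(C)OC(=C(CC=C(C)C)C1=O)[C@]23OO
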